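Readings and results are simulated for an exercise; noise was put on by code.

The reciprocal minute was my unit, since the first thing I wanted from the earlier runs was how fast the starting complex goes in each.

common to all: starting complex 0.50 M

| flask | incoming ligand | remark | time |
|---|---|---|---|
| north-east | 0.30 M | run made earlier |  |
| west | 1.6 M | run made earlier |  |
| ash | 0.250 M |  | 40 min |
| oak | 1.00 M |  | 40 min |
| larch | 1.25 M |  | 40 min |

| run | time / min | complex with three exchanged / % | starting complex / % |
|---|---|---|---|
| north-east | 1.33 | 0.3 | 94.6 |
| north-east | 4.00 | 0 | 85.2 |
| north-east | 8.00 | 0.1 | 74.3 |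
| north-east | 10.0 | 0.8 | 69.3 |
| north-east | 15.0 | 1.8 | 62.1 |
| north-east | 20.0 | 3.1 | 55.6 |
| west | 3.00 | 5.5 | 64.5 |
| west | 6.00 | 18.1 | 45.1 |
| west | 10.0 | 32.5 | 31.4 |
| west | 12.0 | 38.2 | 27.7 |
| west | 15.0 | 45.0 | 23.0 |
| west | 20.0 | 53.7 | 18.0 |

(readings scatter by 0.3 percentage points)

1. final complex with three exchanged, as a percentage of the starting complex charged, for each flask in turn (ash, oak, larch)

Up to its first reading the starting complex fell at 0.0417 min⁻¹ in the north-east run and at 0.146 min⁻¹ in the west run. A straight line through these two readings against c(incoming ligand) gave a slope of 0.0803 M⁻¹ min⁻¹, a pseudo-first-order constant per unit of ligand, and an intercept of 0.0176 min⁻¹, which I read as a loss of starting complex that calls on no ligand. Slope times the c(incoming ligand) of the moment, over the intercept, I called the exchange ratio, a selectivity factor; this value belongs to the ash charge: 1.14.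

The first setting is the ligand charge. By hand the ratio grows in proportion to it, so oak starts at 4.55 and larch at 5.69, both above ash. The runs show something steeper: at 20.0 min the complex with three exchanged read 3.1 % in north-east and 53.7 % in west, a factor of 17.3 against 5.33 in ligand.

The second setting is time. By hand, with the intercept held as read, the ratio sinks as incoming ligand is used, while the complex with three exchanged still gathers. In north-east, between 15.0 min and 20.0 min, the starting complex fell at 0.0221 min⁻¹, slower than at the opening, while the complex with three exchanged read 1.8 % and then 3.1 %. So I committed to an order and no figure: ash poor, larch above oak. The forecast has the same order: 3.5 % for ash, and for oak and larch 43 % and 59 %, these two “with ligand depletion slowing things”.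

The flasks gave 4.62 % in ash, 41.4 % in oak and 53.3 % in larch.

    starting complex + incoming ligand ⇌ leaving ligand + complex with one exchanged (K = 4.00, k = 0.0900 M⁻¹ min⁻¹)
    complex with one exchanged + incoming ligand ⇌ leaving ligand + complex with two exchanged (K = 0.970, k = 0.180 M⁻¹ min⁻¹)
    2 starting complex → self-condensation product (k = 0.0170 M⁻¹ min⁻¹)
    complex with two exchanged + incoming ligand ⇌ leaving ligand + complex with three exchanged (K = 73.0, k = 0.520 M⁻¹ min⁻¹)

In ash at 40.0 min the self-condensation product, counted as the two starting complexes it holds, stood at 28.1 %. With 20 % of its incoming ligand left and the intercept held as read, the exchange ratio of ash reckoned to 0.232, below its start. In oak at that time, with 24 % of its incoming ligand left and the same intercept, the ratio reckoned to 1.08, above that of ash, and the self-condensation product stood at 12.4 %.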